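**Retrosynthetic overview**
1. Target 6 ⇒ pyranoflavanone 5: the chalcone comes from base-induced opening of flavanone ring C. Ring C masks one of the two hydroxyls ortho to the carbonyl, so the pyran can only close on the para oxygen.
2. 5 ⇒ epoxide 4 ⇒ 8-prenylnaringenin 3: a phenol-directed asymmetric epoxidation sets the only stereocentre (R), and a 6-endo phenol-to-epoxide closure forms the pyran C–O bond.
3. 3 ⇒ naringenin 1 + prenol 2 by Friedel–Crafts C-prenylation.
4. Ring order: rings A, B and C are bought with naringenin, the hydroxypyran ring is formed in step 2, and ring C is opened in step 3.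

**Assumptions**
- Commercial naringenin is taken as the racemate. C2 of 3, 4 and 5 is therefore left undefined (4 and 5 are 1:1 epimer pairs at C2). This is harmless because C2 becomes sp2 in step 3.
- The sense of induction of the new step 2 cannot be predicted. The route is written with the enantiomer of the ligand that gives the (9R) product in a test run.

**Route**

Step 1
Reactants: 1 naringenin; 2 prenol
Product: 3 8-prenylnaringenin
Conditions: ZnCl2 (4 equiv), EtOAc, 40 °C; chromatography
Reagents that add atoms: none
Why: Friedel–Crafts C-prenylation in which ZnCl2 ionises prenol to a prenyl cation equivalent that attacks the phloroglucinol-type ring A at C8; the yield is modest because C6 attack competes and that isomer is removed by chromatography, and no stereocentre is formed.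

Step 2
Reactants: 3 8-prenylnaringenin
Product: 5 (9R)-9-hydroxy-8,8-dimethyl-dihydropyrano[2,3-f]-fused naringenin, via (R)-epoxyprenyl-naringenin 4 (not isolated)
Conditions: VO(OiPr)3 (10 mol %), N,N'-(trans-cyclohexane-1,2-diyl)bis(N-hydroxy-2,2-diphenylacetamide) (12 mol %, enantiomer chosen for the configuration of 4), TBHP (1.5 equiv, decane), CH2Cl2/EtOAc, 0 °C; then TFA (20 mol %), 0 °C to rt
Reagents that add atoms: tert-butyl hydroperoxide (TBHP), CC(C)(C)OO
Why: Proposed new method: phenol-directed catalytic asymmetric epoxidation followed by 6-endo epoxide-opening cycloetherification — the acidic 7-OH exchanges onto a chiral bis-hydroxamic acid oxovanadium complex (pentavalent vanadium) that also carries tert-butylperoxide, so oxygen is delivered inside a seven-membered chelate to one face of the neighbouring prenyl alkene and sets the carbinol carbon as (R); epoxide 4 then opens at its tertiary carbon under vanadium/TFA activation by the same 7-O, which forms the pyran C–O bond without touching the stereogenic C–O bond, and the ring-C ether oxygen on the other side of the prenyl group cannot compete; the closest known reaction types are the racemic VO(acac)2/TBHP/TFA oxidative cyclisation of 2-prenylphenols to 3-chromanols and the chiral bis-hydroxamic acid–vanadium epoxidation of allylic and homoallylic alcohols, which has not been shown with a phenol as the directing hydroxyl.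

Step 3
Reactants: 5 (9R)-9-hydroxy-8,8-dimethyl-dihydropyrano[2,3-f]-fused naringenin
Product: 6 (E)-1-[(3R)-3,5,7-trihydroxy-2,2-dimethylchroman-6-yl]-3-(4-hydroxyphenyl)prop-2-en-1-one
Conditions: KOH (10 equiv), EtOH/H2O (1:1), Ar, 50 °C, 30 min; then poured into ice-cold 2 M HCl (pH 3, 0 °C), rapid EtOAc extraction
Reagents that add atoms: none
Why: E1cB retro-oxa-Michael opening of ring C (flavanone-to-chalcone isomerisation, as used to turn 5-hydroxy-7-alkoxyflavanones into 2',6'-dihydroxy-4'-alkoxychalcones), in which excess hydroxide pulls the equilibrium to the open (E)-chalcone polyphenolate and the cold acid quench traps it; the carbinol centre has no epimerisation pathway in base and stays (R), while the racemic C2 centre disappears.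

**Compound list**
1 | naringenin, (±)-5,7-dihydroxy-2-(4-hydroxyphenyl)chroman-4-one | O=C1CC(c2ccc(O)cc2)Oc2cc(O)cc(O)c12 | starting material
2 | prenol, 3-methylbut-2-en-1-ol | CC(C)=CCO | starting material
3 | 8-prenylnaringenin, (±)-5,7-dihydroxy-2-(4-hydroxyphenyl)-8-(3-methylbut-2-en-1-yl)chroman-4-one | O=C1CC(c2ccc(O)cc2)Oc2c(CC=C(C)C)c(O)cc(O)c12 | intermediate
4 | 8-{[(2R)-3,3-dimethyloxiran-2-yl]methyl}-5,7-dihydroxy-2-(4-hydroxyphenyl)chroman-4-one (both C2 epimers) | O=C1CC(c2ccc(O)cc2)Oc2c(C[C@H]3OC3(C)C)c(O)cc(O)c12 | intermediate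
5 | (9R)-5,9-dihydroxy-2-(4-hydroxyphenyl)-8,8-dimethyl-2,3,9,10-tetrahydro-4H,8H-pyrano[2,3-f]chromen-4-one (both C2 epimers) | O=C1CC(c2ccc(O)cc2)Oc2c3C[C@@H](O)C(C)(C)Oc3cc(O)c12 | intermediate
6 | (E)-1-[(3R)-3,5,7-trihydroxy-2,2-dimethyl-3,4-dihydro-2H-chromen-6-yl]-3-(4-hydroxyphenyl)prop-2-en-1-one | CC1(C)Oc2cc(O)c(C(=O)/C=C/c3ccc(O)cc3)c(O)c2C[C@H]1O | target

**Totals**
Total step count: 3. Longest linear sequence: 3.

**Steps most likely to fail, with fallbacks**

Step 2 (the proposed new step). The risks are low enantioselectivity, because the other phenols and the 5-OH/ketone chelate can bind vanadium, and some 5-exo closure. The fallback uses known chemistry, sets out from 3 and comes back to the route at 4. TIPSCl/imidazole in DMF gives 7,4'-bis-O-triisopropylsilyl-8-prenylnaringenin F4, with the hydrogen-bonded 5-OH left free. Shi epoxidation follows, using the D-fructose-derived ketone 1,2:4,5-di-O-isopropylidene-β-D-erythro-2,3-hexodiulo-2,6-pyranose with Oxone (2KHSO5·KHSO4·K2SO4) and K2CO3 in MeCN/dimethoxymethane/aqueous buffer at 0 °C. Its spiro transition state gives the (R)-epoxide of ArCH2–CH=CMe2 olefins, here the (R)-epoxide bis-silyl ether F5. HF·pyridine in THF removes both silyl groups to release 4, which closes 6-endo to 5 under the same acidic conditions.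

Step 3. The risks are re-closure of the 2',6'-dihydroxychalcone to a flavanone during acidification and retro-aldol cleavage in hot alkali. The fallback sets out from 5 and comes back at 6. Excess NaH with MOMCl in DMF opens ring C by E1cB and traps every oxygen irreversibly, giving the tetrakis(methoxymethyl) ether of the chalcone F6. HCl in MeOH at 40 °C then removes the four MOM groups to give 6.

Step 1. The risks are modest C8/C6 selectivity, over-prenylation and acid-induced chroman formation. The fallback sets out from 1 and comes back at 3. Ac2O/pyridine (2.2 equiv, 0 °C) gives 7,4'-di-O-acetylnaringenin F1. Mitsunobu etherification of the remaining 5-OH with prenol 2 (PPh3, DIAD, THF) gives 5-O-prenyl-7,4'-di-O-acetylnaringenin F2. A Claisen–Cope cascade catalysed by Eu(fod)3, europium tris(6,6,7,7,8,8,8-heptafluoro-2,2-dimethyloctane-3,5-dionate), in CHCl3 at 60 °C moves the prenyl group to C8 and gives 8-prenyl-7,4'-di-O-acetylnaringenin F3. K2CO3/MeOH removes the acetates to give 3.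

**Further compounds**
F1 | step 1 | 7,4'-di-O-acetylnaringenin | O=C1CC(c2ccc(OC(C)=O)cc2)Oc2cc(OC(C)=O)cc(O)c12
F2 | step 1 | 5-O-prenyl-7,4'-di-O-acetylnaringenin | O=C1CC(c2ccc(OC(C)=O)cc2)Oc2cc(OC(C)=O)cc(OCC=C(C)C)c12
F3 | step 1 | 8-prenyl-7,4'-di-O-acetylnaringenin | O=C1CC(c2ccc(OC(C)=O)cc2)Oc2c(CC=C(C)C)c(OC(C)=O)cc(O)c12
F4 | step 2 | 7,4'-bis-O-triisopropylsilyl-8-prenylnaringenin | O=C1CC(c2ccc(O[Si](C(C)C)(C(C)C)C(C)C)cc2)Oc2c(CC=C(C)C)c(O[Si](C(C)C)(C(C)C)C(C)C)cc(O)c12
F5 | step 2 | 8-{[(2R)-3,3-dimethyloxiran-2-yl]methyl}-7,4'-bis-O-triisopropylsilylnaringenin | O=C1CC(c2ccc(O[Si](C(C)C)(C(C)C)C(C)C)cc2)Oc2c(C[C@H]3OC3(C)C)c(O[Si](C(C)C)(C(C)C)C(C)C)cc(O)c12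
F6 | step 3 | (E)-1-[(3R)-3,5,7-tris(methoxymethoxy)-2,2-dimethylchroman-6-yl]-3-[4-(methoxymethoxy)phenyl]prop-2-en-1-one | CC1(C)Oc2cc(OCOC)c(C(=O)/C=C/c3ccc(OCOC)cc3)c(OCOC)c2C[C@H]1OCOC
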